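**Plan**

1. Retrosynthetic cuts, in order: the carboxyl is masked as an n-propyl ester (a temporary lipophilic tail); the O1–C2 bond of the dihydropyran ring is opened to an achiral 2-methyl-6-alkenyl-1,4-benzoquinol (stored as the quinone, before that as the dimethyl ether); the carboxyl carbon C12′ goes back to the E-methyl group at the end of a farnesyl chain; the aryl–C1′ bond is cut to an arylcopper and (2E,6E)-farnesyl bromide.
2. Forward: the benzene ring is bought; the intact C15 chain is joined to it; the chain terminus is oxidised and esterified; the quinone is unmasked; the dihydropyran ring, the only ring made, is closed by a tocopherol cyclase; the tail is hydrolysed.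
3. Enabling feature: in the quinol the C1 hydroxyl oxygen and C3′ of the E-trisubstituted C2′=C3′ alkene are the ends of a six-atom array (O, aromatic C1, aromatic C6, C1′, C2′, C3′). Markovnikov protonation at C2′ therefore puts a tertiary cation exactly where the oxygen closes the ring, while the C6′=C7′ alkene is out of reach of both hydroxyl groups and the C10′=C11′ alkene is deactivated by conjugation to the carboxyl.
4. Stereochemistry: C2 (R), the only stereocentre, is set by the enzyme on an achiral substrate; the 2′E and 6′E alkenes come from (2E,6E)-farnesyl bromide (2′E is what the cyclase needs, 6′E survives into the target); 10′E comes from the E-selective allylic oxidation with SeO2.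

Key step: step 9

Assumption: a purified recombinant tocopherol cyclase that delivers the 2R sense of ring closure on the substrate analogue 14 is available from a first screen. Side-chain carbons are numbered C1′ (benzylic) to C12′ (carboxyl); quinol ring carbons are numbered C1 (hydroxyl-bearing carbon between methyl and chain) to C6.

**Route**

Step 1
Reactants: 1 4-methoxy-2-methylphenol
Product: 2 2-bromo-4-methoxy-6-methylphenol
Conditions: NBS (1.0 equiv), CH2Cl2, 0 °C to rt
Reagents that add atoms: N-bromosuccinimide, O=C1CCC(=O)N1Br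
Why: Electrophilic aromatic bromination should go to the only free position ortho to the hydroxyl group, the strongest director on the ring, because the para position is blocked by the methoxy group.

Step 2
Reactants: 2 2-bromo-4-methoxy-6-methylphenol
Product: 3 1-bromo-2,5-dimethoxy-3-methylbenzene
Conditions: MeI, K2CO3, acetone, reflux
Reagents that add atoms: iodomethane, CI
Why: Williamson O-methylation of the phenoxide masks the quinol as its dimethyl ether, which is inert to the organometallic step and to the later side-chain oxidations.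

Step 3
Reactants: 3 1-bromo-2,5-dimethoxy-3-methylbenzene; 4 (2E,6E)-farnesyl bromide ((2E,6E)-1-bromo-3,7,11-trimethyldodeca-2,6,10-triene)
Product: 7 2,5-dimethoxy-1-methyl-3-[(2E,6E)-3,7,11-trimethyldodeca-2,6,10-trien-1-yl]benzene, via aryllithium 5 (not isolated), via arylcopper 6 (not isolated)
Conditions: n-BuLi, THF, −78 °C; CuBr·SMe2 (1.0 equiv), −78 to −40 °C; then 4, −78 °C to rt
Reagents that add atoms: none
Why: Bromine–lithium exchange and transmetalation give an arylcopper that should displace the allylic bromide at its primary carbon (organocopper SN2 allylation) with the 2E and 6E geometry of the farnesyl unit retained.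

Step 4
Reactants: 7 2,5-dimethoxy-1-methyl-3-[(2E,6E)-3,7,11-trimethyldodeca-2,6,10-trien-1-yl]benzene
Product: 8 (2E,6E,10E)-12-(2,5-dimethoxy-3-methylphenyl)-2,6,10-trimethyldodeca-2,6,10-trien-1-ol
Conditions: SeO2 (0.3 equiv), t-BuOOH (3 equiv), salicylic acid (0.1 equiv), CH2Cl2, rt
Reagents that add atoms: selenium dioxide, O=[Se]=O (catalytic oxygen carrier); tert-butyl hydroperoxide, CC(C)(C)OO (terminal oxidant)
Why: The Riley allylic oxidation (ene reaction followed by [2,3]-sigmatropic shift) should hydroxylate the E-methyl group of the terminal, least hindered trisubstituted alkene, the site it prefers in farnesyl derivatives, which fixes the 10′E geometry, and any over-oxidised enal 9 joins the stream at step 5.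

Step 5
Reactants: 8 (2E,6E,10E)-12-(2,5-dimethoxy-3-methylphenyl)-2,6,10-trimethyldodeca-2,6,10-trien-1-ol
Product: 9 (2E,6E,10E)-12-(2,5-dimethoxy-3-methylphenyl)-2,6,10-trimethyldodeca-2,6,10-trienal
Conditions: activated MnO2 (excess), CH2Cl2, rt
Reagents that add atoms: none
Why: Activated MnO2 oxidises allylic alcohols selectively to enals without E/Z isomerisation and should leave the electron-rich arene and the isolated alkenes untouched.

Step 6
Reactants: 9 (2E,6E,10E)-12-(2,5-dimethoxy-3-methylphenyl)-2,6,10-trimethyldodeca-2,6,10-trienal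
Product: 10 (2E,6E,10E)-12-(2,5-dimethoxy-3-methylphenyl)-2,6,10-trimethyldodeca-2,6,10-trienoic acid
Conditions: NaClO2, NaH2PO4, 2-methyl-2-butene (excess), t-BuOH/H2O, rt
Reagents that add atoms: sodium chlorite, [Na+].[O-]Cl=O
Why: The Pinnick oxidation converts the enal into the acid without touching the alkenes, with 2-methyl-2-butene scavenging the hypochlorous acid that could otherwise chlorinate the dimethoxyarene or the isolated alkenes.

Step 7
Reactants: 10 (2E,6E,10E)-12-(2,5-dimethoxy-3-methylphenyl)-2,6,10-trimethyldodeca-2,6,10-trienoic acid; 11 1-bromopropane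
Product: 12 propyl (2E,6E,10E)-12-(2,5-dimethoxy-3-methylphenyl)-2,6,10-trimethyldodeca-2,6,10-trienoate
Conditions: K2CO3, DMF, rt
Reagents that add atoms: none
Why: SN2 O-alkylation of the carboxylate installs an n-propyl tail that brings the side chain (C1′ to C12′, the ester oxygen and three propyl carbons) to the 16-atom backbone of a geranylgeranyl or phytyl group, the hydrophobic recognition element of the cyclase, and that is removed again in step 10.

Step 8
Reactants: 12 propyl (2E,6E,10E)-12-(2,5-dimethoxy-3-methylphenyl)-2,6,10-trimethyldodeca-2,6,10-trienoate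
Product: 13 propyl (2E,6E,10E)-2,6,10-trimethyl-12-(5-methyl-3,6-dioxocyclohexa-1,4-dien-1-yl)dodeca-2,6,10-trienoate
Conditions: (NH4)2Ce(NO3)6 (2.5 equiv), MeCN/H2O, 0 °C
Reagents that add atoms: water, O
Why: Oxidative demethylation of the 1,4-dimethoxyarene by the tetravalent cerium salt (two one-electron oxidations, attack of water, loss of methanol) should give the para-quinone, the air-stable storage form of the cyclization substrate, faster than the alkenes or the ester react.

Step 9
Reactants: 13 propyl (2E,6E,10E)-2,6,10-trimethyl-12-(5-methyl-3,6-dioxocyclohexa-1,4-dien-1-yl)dodeca-2,6,10-trienoate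
Product: 15 propyl (2E,6E)-9-[(2R)-6-hydroxy-2,8-dimethyl-3,4-dihydro-2H-chromen-2-yl]-2,6-dimethylnona-2,6-dienoate, via quinol 14 (not isolated)
Conditions: Na2S2O4 (1.5 equiv), degassed potassium phosphate buffer pH 7.0, 2-hydroxypropyl-β-cyclodextrin, argon, rt; then purified recombinant tocopherol cyclase (chosen from a panel for the 2R chromanol), 30 °C, dark
Reagents that add atoms: none
Why: Proposed new method: a tocopherol cyclase has not been shown to turn over a quinol whose isoprenoid tail is interrupted beyond C11′ by an ester-linked n-propyl group, and the closest known reaction is its native conversion of 2-methyl-6-geranylgeranyl-1,4-benzoquinol into (R)-δ-tocotrienol and of the phytyl analogue into (R)-δ-tocopherol. Mechanistically an active-site acid protonates C2′ of the E-configured C2′=C3′ alkene while the C1 hydroxyl oxygen, at the other end of the array O–C1–C6–C1′–C2′–C3′, adds to the re face of the developing tertiary cation at C3′ from the side opposite to the proton (anti addition, as in the native reaction), which closes the dihydropyran ring in the 6-endo-trig mode. The new quaternary stereocentre C2 is controlled by the enzyme pocket alone, since 14 is achiral; the native reaction gives only 2R chromanols, and the CIP priorities at C2 (O1 > C3 > chain CH2 > CH3) are the same in 15 as in δ-tocotrienol. The elements the enzyme is known to recognise are kept: the free C1 hydroxyl, the E geometry of the C2′=C3′ alkene and a lipophilic tail, here restored to the 16-atom backbone of the native chain by the propyl ester. The step needs site selectivity among three alkenes and two hydroxyl groups and freedom from a racemic background reaction: the C6′=C7′ alkene corresponds to the alkene that the native geranylgeranyl substrate carries through unchanged and lies out of reach of both hydroxyl groups, the C10′=C11′ alkene is conjugated to the ester and too electron-poor to be protonated, only the C1 hydroxyl can reach C3′ through a six-membered transition state, and at pH 7 no uncatalysed cyclization should compete. The quinone 13 cannot cyclize, so reduction by dithionite under argon supplies the quinol oxidation level immediately before the enzyme acts.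

Step 10
Reactants: 15 propyl (2E,6E)-9-[(2R)-6-hydroxy-2,8-dimethyl-3,4-dihydro-2H-chromen-2-yl]-2,6-dimethylnona-2,6-dienoate
Product: 16 (2E,6E)-9-[(2R)-6-hydroxy-2,8-dimethyl-3,4-dihydro-2H-chromen-2-yl]-2,6-dimethylnona-2,6-dienoic acid
Conditions: LiOH·H2O, THF/H2O (degassed), argon, 40 °C; then 1 M HCl to pH 3
Reagents that add atoms: lithium hydroxide, [Li+].[OH-]
Why: Saponification (acyl–oxygen cleavage) of the propyl ester removes the tail, while the quaternary ether stereocentre C2 and both alkene geometries should be unaffected by aqueous hydroxide and exclusion of oxygen protects the chromanol.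

**Compound list**

1 | 4-methoxy-2-methylphenol | COc1ccc(O)c(C)c1 | starting material
2 | 2-bromo-4-methoxy-6-methylphenol | COc1cc(C)c(O)c(Br)c1 | intermediate
3 | 1-bromo-2,5-dimethoxy-3-methylbenzene | COc1cc(C)c(OC)c(Br)c1 | intermediate
4 | (2E,6E)-farnesyl bromide, (2E,6E)-1-bromo-3,7,11-trimethyldodeca-2,6,10-triene | CC(C)=CCC/C(C)=C/CC/C(C)=C/CBr | starting material
5 | (2,5-dimethoxy-3-methylphenyl)lithium (not isolated) | COc1cc(C)c(OC)c([Li])c1 | intermediate
6 | (2,5-dimethoxy-3-methylphenyl)copper (not isolated) | COc1cc(C)c(OC)c([Cu])c1 | intermediate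
7 | 2,5-dimethoxy-1-methyl-3-[(2E,6E)-3,7,11-trimethyldodeca-2,6,10-trien-1-yl]benzene | COc1cc(C)c(OC)c(C/C=C(\C)CC/C=C(\C)CCC=C(C)C)c1 | intermediate
8 | (2E,6E,10E)-12-(2,5-dimethoxy-3-methylphenyl)-2,6,10-trimethyldodeca-2,6,10-trien-1-ol | COc1cc(C)c(OC)c(C/C=C(\C)CC/C=C(\C)CC/C=C(\C)CO)c1 | intermediate
9 | (2E,6E,10E)-12-(2,5-dimethoxy-3-methylphenyl)-2,6,10-trimethyldodeca-2,6,10-trienal | COc1cc(C)c(OC)c(C/C=C(\C)CC/C=C(\C)CC/C=C(\C)C=O)c1 | intermediate
10 | (2E,6E,10E)-12-(2,5-dimethoxy-3-methylphenyl)-2,6,10-trimethyldodeca-2,6,10-trienoic acid | COc1cc(C)c(OC)c(C/C=C(\C)CC/C=C(\C)CC/C=C(\C)C(=O)O)c1 | intermediate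
11 | 1-bromopropane | CCCBr | starting material
12 | propyl (2E,6E,10E)-12-(2,5-dimethoxy-3-methylphenyl)-2,6,10-trimethyldodeca-2,6,10-trienoate | COc1cc(C)c(OC)c(C/C=C(\C)CC/C=C(\C)CC/C=C(\C)C(=O)OCCC)c1 | intermediate
13 | propyl (2E,6E,10E)-2,6,10-trimethyl-12-(5-methyl-3,6-dioxocyclohexa-1,4-dien-1-yl)dodeca-2,6,10-trienoate | CC1=CC(=O)C=C(C/C=C(\C)CC/C=C(\C)CC/C=C(\C)C(=O)OCCC)C1=O | intermediate
14 | propyl (2E,6E,10E)-12-(2,5-dihydroxy-3-methylphenyl)-2,6,10-trimethyldodeca-2,6,10-trienoate (not isolated) | Cc1cc(O)cc(C/C=C(\C)CC/C=C(\C)CC/C=C(\C)C(=O)OCCC)c1O | intermediate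
15 | propyl (2E,6E)-9-[(2R)-6-hydroxy-2,8-dimethyl-3,4-dihydro-2H-chromen-2-yl]-2,6-dimethylnona-2,6-dienoate | C/C(=C\CC[C@]1(C)CCc2cc(O)cc(C)c2O1)CC/C=C(\C)C(=O)OCCC | intermediate
16 | (2E,6E)-9-[(2R)-6-hydroxy-2,8-dimethyl-3,4-dihydro-2H-chromen-2-yl]-2,6-dimethylnona-2,6-dienoic acid | C/C(=C\CC[C@]1(C)CCc2cc(O)cc(C)c2O1)CC/C=C(\C)C(=O)O | target

**Step count**

Total steps: 10. Longest linear sequence: 10 steps (1 to 16).

**Steps most likely to fail, with fallbacks**

Step 9. The cyclase may fail to bind or turn over the ester-interrupted chain, or may close the ring with incomplete facial control. The fallback uses known chemistry and sets out from 13. Reduction with aqueous Na2S2O4 in a degassed two-phase system with EtOAc gives 14, which is used at once. The same O–C bond is then closed without the enzyme by Brønsted acid catalysis (catalytic p-TsOH·H2O, toluene, 40 °C, argon), the standard Markovnikov cyclization of alkenylquinols to chromanols; the alkene next to the phenol should react first. This should give 15 together with its enantiomer, propyl (2E,6E)-9-[(2S)-6-hydroxy-2,8-dimethyl-3,4-dihydro-2H-chromen-2-yl]-2,6-dimethylnona-2,6-dienoate F1, as the racemate. Preparative HPLC on a cellulose tris(3,5-dimethylphenylcarbamate) stationary phase should separate the two, and the fallback comes back to the route at 15.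

Step 4. The ene reaction may not discriminate between the terminal E-methyl group and the allylic positions of the two inner alkenes, and the allylic alcohol may be over-oxidised. In the fallback the oxygen is introduced before the arene is attached. (2E,6E)-Farnesyl acetate F2 (purchased), in which the acetoxy group deactivates the neighbouring alkene, is hydroxylated under the conditions of step 4 to (2E,6E,10E)-12-hydroxy-3,7,11-trimethyldodeca-2,6,10-trien-1-yl acetate F3. Silylation (TBSCl, imidazole, DMF) gives (2E,6E,10E)-12-[(tert-butyldimethylsilyl)oxy]-3,7,11-trimethyldodeca-2,6,10-trien-1-yl acetate F4. Methanolysis of the acetate (K2CO3, MeOH) gives (2E,6E,10E)-12-[(tert-butyldimethylsilyl)oxy]-3,7,11-trimethyldodeca-2,6,10-trien-1-ol F5, and PPh3/CBr4 (CH2Cl2, 0 °C) gives {[(2E,6E,10E)-12-bromo-2,6,10-trimethyldodeca-2,6,10-trien-1-yl]oxy}(tert-butyl)dimethylsilane F6. Coupling of F6 with arylcopper 6, made from 3 exactly as in step 3, should give tert-butyl{[(2E,6E,10E)-12-(2,5-dimethoxy-3-methylphenyl)-2,6,10-trimethyldodeca-2,6,10-trien-1-yl]oxy}dimethylsilane F7, and Bu4NF in THF releases the alcohol. The fallback sets out from 3 and comes back to the route at 8.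

Step 3. The arylcopper may attack the allylic bromide at the tertiary end (SN2′ transposition), the 2E geometry may erode, or the bromide may homocouple. The fallback avoids organometallic reagents and sets out from 1. Deprotonation (NaH, toluene, 0 °C) gives sodium 4-methoxy-2-methylphenolate F8. In the non-polar medium F8 should be alkylated by 4 through the tight ion pair at its only free ortho carbon (ortho-C-allylation of a phenoxide), giving 4-methoxy-2-methyl-6-[(2E,6E)-3,7,11-trimethyldodeca-2,6,10-trien-1-yl]phenol F9. O-Methylation of F9 (MeI, K2CO3, acetone) then gives the dimethyl ether, so the fallback comes back to the route at 7 and bypasses steps 1 to 3.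

**Further compounds**

F1 | step 9 | propyl (2E,6E)-9-[(2S)-6-hydroxy-2,8-dimethyl-3,4-dihydro-2H-chromen-2-yl]-2,6-dimethylnona-2,6-dienoate | C/C(=C\CC[C@@]1(C)CCc2cc(O)cc(C)c2O1)CC/C=C(\C)C(=O)OCCC
F2 | step 4 | (2E,6E)-farnesyl acetate, (2E,6E)-3,7,11-trimethyldodeca-2,6,10-trien-1-yl acetate (purchased) | CC(C)=CCC/C(C)=C/CC/C(C)=C/COC(C)=O
F3 | step 4 | (2E,6E,10E)-12-hydroxy-3,7,11-trimethyldodeca-2,6,10-trien-1-yl acetate | CC(=O)OC/C=C(\C)CC/C=C(\C)CC/C=C(\C)CO
F4 | step 4 | (2E,6E,10E)-12-[(tert-butyldimethylsilyl)oxy]-3,7,11-trimethyldodeca-2,6,10-trien-1-yl acetate | CC(=O)OC/C=C(\C)CC/C=C(\C)CC/C=C(\C)CO[Si](C)(C)C(C)(C)C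
F5 | step 4 | (2E,6E,10E)-12-[(tert-butyldimethylsilyl)oxy]-3,7,11-trimethyldodeca-2,6,10-trien-1-ol | OC/C=C(\C)CC/C=C(\C)CC/C=C(\C)CO[Si](C)(C)C(C)(C)C
F6 | step 4 | {[(2E,6E,10E)-12-bromo-2,6,10-trimethyldodeca-2,6,10-trien-1-yl]oxy}(tert-butyl)dimethylsilane | BrC/C=C(\C)CC/C=C(\C)CC/C=C(\C)CO[Si](C)(C)C(C)(C)C
F7 | step 4 | tert-butyl{[(2E,6E,10E)-12-(2,5-dimethoxy-3-methylphenyl)-2,6,10-trimethyldodeca-2,6,10-trien-1-yl]oxy}dimethylsilane | COc1cc(C)c(OC)c(C/C=C(\C)CC/C=C(\C)CC/C=C(\C)CO[Si](C)(C)C(C)(C)C)c1
F8 | step 3 | sodium 4-methoxy-2-methylphenolate | COc1ccc([O-])c(C)c1.[Na+]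
F9 | step 3 | 4-methoxy-2-methyl-6-[(2E,6E)-3,7,11-trimethyldodeca-2,6,10-trien-1-yl]phenol | COc1cc(C)c(O)c(C/C=C(\C)CC/C=C(\C)CCC=C(C)C)c1
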